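**Retrosynthetic overview**
- The two exocyclic methylenes (on the lactone and on the acrolein unit) and the two acetates are added last, by Mannich methylenations and acylation; this leads back to hydroxy lactone 25.
- Key disconnection: the lactone O–C6 bond together with the ring bond C7–C8. One Lewis-acid Prins/lactonization folds the acyclic aldehyde ester 23; the cyclohexane (C5–C10) and the γ-lactone close in the same step, and no ring exists before it.
- Enabling feature: C7 of the cyclohexane ring lies between the lactone carbinol C6 and the acetoxy carbinol C8 and carries the CH2–C12 arm of the lactone ring. An E-C6=C7 alkene therefore sits 6-endo to a C8 aldehyde and within reach of the C12 carbonyl oxygen; anti addition across it in a chair gives the trans ring fusion and the equatorial C8 oxygen.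
- The C5/C10 pair of 23 comes from two chirality-transferring Claisen rearrangements: Eschenmoser–Claisen from a C6 carbinol (sets quaternary C10) and Johnson–Claisen from a C7 carbinol (sets C5).
- The two carbinols come from a Noyori transfer hydrogenation of an ynone and a titanium acetate aldol.

Key step: step 12

Remark: carbons are numbered as in elemanolides (ring C5–C10, lactone carbinol C6, lactone carbonyl C12, acetoxy carbinol C8, acetoxymethyl C14, formyl C15); TBS = tert-butyldimethylsilyl, TBDPS = tert-butyldiphenylsilyl.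

**Step 1**
Reactants: 1 tert-butyldimethyl(prop-2-yn-1-yloxy)silane; 2 ethyl 2,2-diethoxyacetate
Product: 4 5-(TBS-oxy)-1,1-diethoxypent-3-yn-2-one, via lithium acetylide 3 (not isolated)
Conditions: n-BuLi, THF, −78 °C; then 2, −78 °C; aq. NH4Cl
Reagents that add atoms: none
Why: Acylation of an alkynyllithium by an ester; the α,α-diethoxy ester gives a chelated lithium hemiketalate that is stable at −78 °C and releases the ynone only on quench, so over-addition should not occur, and no stereocenter is formed.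

**Step 2**
Reactants: 4 ynone
Product: 5 (2R)-5-(TBS-oxy)-1,1-diethoxypent-3-yn-2-ol
Conditions: RuCl[(S,S)-TsDPEN](p-cymene) (1 mol%), i-PrOH, rt
Reagents that add atoms: none
Why: Noyori asymmetric transfer hydrogenation of an alkynyl ketone; with the alkynyl group in the place that an aryl group takes in the CH/π model, the (S,S)-catalyst should give the 2R carbinol (the later C6).

**Step 3**
Reactants: 5 (2R)-propargylic alcohol
Product: 7 (2R,3Z)-5-(TBS-oxy)-1,1-diethoxy-4-iodopent-3-en-2-ol, via cyclic alkenylaluminate 6 (not isolated)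
Conditions: NaAlH2(OCH2CH2OMe)2, THF, 0 °C; then I2, −78 °C
Reagents that add atoms: iodine, II
Why: Hydroxyl-directed trans-hydroalumination of a propargylic alcohol; the alkoxide delivers hydride to the proximal alkyne carbon and leaves aluminium on the distal one, and iodinolysis of the C–Al bond with retention gives the Z iodide (the silyl ether oxygen does not direct).

**Step 4**
Reactants: 7 (2R,3Z)-iodo alkenol; 8 tributyl(ethenyl)stannane
Product: 9 (2R,3E)-4-[(TBS-oxy)methyl]-1,1-diethoxyhexa-3,5-dien-2-ol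
Conditions: Pd(PPh3)4 (5 mol%), CuI (10 mol%), DMF, 40 °C
Reagents that add atoms: none
Why: Stille coupling of an alkenyl iodide with retention of the double-bond geometry and tolerance of the free hydroxyl group; it places the vinyl group cis to the carbinol carbon.

**Step 5**
Reactants: 9 (2R,3E)-dienol; 10 N,N-dimethylacetamide dimethyl acetal
Product: 12 (3R,4E)-3-[(TBS-oxy)methyl]-3-ethenyl-6,6-diethoxy-N,N-dimethylhex-4-enamide, via ketene N,O-acetal 11 (not isolated)
Conditions: 10 (3 equiv), toluene, 110 °C, sealed tube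
Reagents that add atoms: none
Why: Eschenmoser–Claisen rearrangement through a chair with the CH(OEt)2 group equatorial; suprafacial transfer of the carbinol chirality should create the quaternary center (3R, the later C10) and the E alkene in one event.

**Step 6**
Reactants: 12 amide acetal
Product: 13 (3R,4E)-3-[(TBS-oxy)methyl]-3-ethenyl-N,N-dimethyl-6-oxohex-4-enamide
Conditions: PPTS (cat.), acetone/H2O (10:1), 40 °C
Reagents that add atoms: water, O
Why: Acid-catalysed hydrolysis of an allylic acetal through a conjugated oxocarbenium ion, mild enough to leave the primary TBS ether and the E alkene untouched.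

**Step 7**
Reactants: 13 enal; 14 tert-butyl acetate
Product: 17 tert-butyl (3R,4E,6R)-6-[(TBS-oxy)methyl]-6-[2-(dimethylamino)-2-oxoethyl]-3-hydroxyocta-4,7-dienoate, via lithium enolate 15 (not isolated), via titanium enolate 16 (not isolated)
Conditions: 14, LiN(iPr)2, Et2O, −78 °C; CpTiCl(OR*)2 (R*OH = 1,2:5,6-di-O-isopropylidene-α-D-glucofuranose), −78 → −30 °C; then 13, −78 °C; aq. NH4F
Reagents that add atoms: none
Why: Duthaler–Hafner acetate aldol addition; the cyclopentadienyl titanium enolate with two diacetone-D-glucose ligands is expected to add 1,2 to the Re face of the enal, which sets the 3R carbinol (the chirality source for C5) under reagent control.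

**Step 8**
Reactants: 17 (3R)-allylic alcohol; 18 triethyl orthoacetate
Product: 20 1-tert-butyl 7-ethyl (3E,5R)-5-[(2R)-1-(TBS-oxy)-2-[2-(dimethylamino)-2-oxoethyl]but-3-en-2-yl]hept-3-enedioate, via mixed ketene acetal 19 (not isolated)
Conditions: 18 (excess), EtCO2H (cat.), 135 °C, removal of EtOH
Reagents that add atoms: none
Why: Johnson–Claisen rearrangement through a chair with the CH2CO2t-Bu group equatorial; the 3R carbinol chirality should be transferred to C5 (5R), the E-β,γ-unsaturated ester is formed, and the two-carbon ester arm is installed.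

**Step 9**
Reactants: 20 diester amide
Product: 21 tert-butyl (3E,5R)-5-[(2R)-1-(TBS-oxy)-2-[2-(dimethylamino)-2-oxoethyl]but-3-en-2-yl]-7-hydroxyhept-3-enoate
Conditions: LiBH4, THF, 0 °C → rt
Reagents that add atoms: none
Why: Chemoselective borohydride reduction; LiBH4 reduces the ethyl ester but should leave the hindered tert-butyl ester and the tertiary amide.

**Step 10**
Reactants: 21 primary alcohol
Product: 22 tert-butyl (3E,5R)-5-[(2R)-1-(TBS-oxy)-2-[2-(dimethylamino)-2-oxoethyl]but-3-en-2-yl]-7-(TBDPS-oxy)hept-3-enoate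
Conditions: TBDPSCl, imidazole, DMF, rt
Reagents that add atoms: tert-butyl(chloro)diphenylsilane, CC(C)(C)[Si](Cl)(c1ccccc1)c1ccccc1
Why: Silylation of a primary alcohol; the bulky TBDPS ether is a poor nucleophile toward the cation of step 12 and survives the later acidic removal of the TBS group.

**Step 11**
Reactants: 22 amide
Product: 23 tert-butyl (3E,5R,6R)-6-[(TBS-oxy)methyl]-5-[2-(TBDPS-oxy)ethyl]-6-ethenyl-8-oxooct-3-enoate
Conditions: Cp2Zr(H)Cl (1.5 equiv), THF, rt, 20 min; silica gel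
Reagents that add atoms: none
Why: Partial reduction of a tertiary amide with the Schwartz reagent, which stops at a zirconated hemiaminal that gives the aldehyde on work-up; esters are inert and the amide should react faster than the hindered vinyl group is hydrozirconated.

**Step 12**
Reactants: 23 aldehyde ester
Product: 25 (3aR,4S,6R,7S,7aR)-6-[(TBS-oxy)methyl]-7-[2-(TBDPS-oxy)ethyl]-6-ethenyl-4-hydroxyhexahydro-1-benzofuran-2(3H)-one, via O-tert-butyl lactonium ion 24 (not isolated)
Conditions: MeAlCl2 (1.2 equiv), CH2Cl2, −78 → −30 °C; cold 0.5 M HCl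
Reagents that add atoms: none
Why: MeAlCl2 binds the C8 aldehyde, the E-C6=C7 alkene attacks it through C7 in a chair transition state while the carbonyl oxygen of the tert-butyl ester adds anti at C6, and the lactonium ion 24 loses 2-methylpropene (the proton is taken up by the Al–Me bond as methane). The closest known reactions are the Lewis-acid Prins carbocyclization of δ,ε-unsaturated aldehydes and the carboxyl-terminated cation–olefin cyclization of E-β,γ-unsaturated acids to trans-fused γ-lactones (as with homofarnesic acid), merged here into one event. The cyclohexane closes 6-endo-trig by C7–C8 bond formation and the lactone closes 5-endo-trig by O–C6 bond formation. C6 and C7 follow from anti addition across the E alkene in the chair (lactone oxygen and C11 both equatorial, hence the trans fusion); C8 follows from the equatorial aluminium-bound oxygen, which avoids a 1,3-diaxial clash with the axial CH2OTBS group on C10; all three are set relative to C5 and C10 because the chair with the C5 side chain and the vinyl group equatorial is preferred. The step needs attack through C7 and not C6, which is secured because only the C6 cation can be closed to a five-membered lactone; it also needs lactone closure to outrun chloride transfer, proton loss and capture by a silyl ether oxygen, which the antiperiplanar ester carbonyl, the bulk of the TBDPS group and the absence of a more nucleophilic alkene (the vinyl group could only close 5-endo) should secure.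

**Step 13**
Reactants: 25 hydroxy lactone
Product: 28 (3aR,4S,6R,7S,7aR)-6-[(TBS-oxy)methyl]-7-[2-(TBDPS-oxy)ethyl]-6-ethenyl-4-hydroxy-3-methylidenehexahydro-1-benzofuran-2(3H)-one, via Mannich base 26 (not isolated), via ammonium iodide 27 (not isolated)
Conditions: LiN(iPr)2 (2.5 equiv), THF, −78 °C; CH2=NMe2+ I−, −78 °C → rt; MeI, MeOH, rt; aq. NaHCO3, CH2Cl2
Reagents that add atoms: Eschenmoser's salt, C=[N+](C)C.[I-]; iodomethane, CI (its methyl group stays only in intermediate 27)
Why: Mannich α-methylenation of a lactone; the lactone enolate (formed beside the C8 alkoxide) is aminomethylated, and quaternization followed by E1cB loss of trimethylamine gives the exocyclic alkene, the transient center at C11 being lost again.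

**Step 14**
Reactants: 28 α-methylene lactone
Product: 29 (3aR,4S,6R,7S,7aR)-7-[2-(TBDPS-oxy)ethyl]-6-ethenyl-4-hydroxy-6-(hydroxymethyl)-3-methylidenehexahydro-1-benzofuran-2(3H)-one
Conditions: CSA (cat.), MeOH/CH2Cl2, 0 °C
Reagents that add atoms: none
Why: Acid-catalysed methanolysis of a primary TBS ether, which should be far faster than cleavage of the TBDPS ether.

**Step 15**
Reactants: 29 diol
Product: 30 [(3aR,4S,6R,7S,7aR)-4-acetoxy-7-[2-(TBDPS-oxy)ethyl]-6-ethenyl-3-methylidene-2-oxooctahydro-1-benzofuran-6-yl]methyl acetate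
Conditions: Ac2O, pyridine, DMAP (cat.), CH2Cl2, rt
Reagents that add atoms: acetic anhydride, CC(=O)OC(C)=O
Why: Nucleophile-catalysed acylation of the primary and the secondary hydroxyl group.

**Step 16**
Reactants: 30 diacetate
Product: 31 [(3aR,4S,6R,7S,7aR)-4-acetoxy-6-ethenyl-7-(2-hydroxyethyl)-3-methylidene-2-oxooctahydro-1-benzofuran-6-yl]methyl acetate
Conditions: HF·pyridine, pyridine, THF, 0 °C → rt
Reagents that add atoms: none
Why: Fluoride-mediated cleavage of the silyl ether under buffered acidic conditions that spare the acetates and the Michael-acceptor lactone.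

**Step 17**
Reactants: 31 primary alcohol
Product: 32 [(3aR,4S,6R,7S,7aR)-4-acetoxy-6-ethenyl-3-methylidene-2-oxo-7-(2-oxoethyl)octahydro-1-benzofuran-6-yl]methyl acetate
Conditions: Dess–Martin periodinane, NaHCO3, CH2Cl2, rt
Reagents that add atoms: none
Why: Dess–Martin oxidation of a primary alcohol under buffered neutral conditions, which should not epimerize C5 or move the acetates.

**Step 18**
Reactants: 32 aldehyde
Product: 34 [(3aR,4S,6R,7R,7aR)-4-acetoxy-6-ethenyl-3-methylidene-2-oxo-7-(3-oxoprop-1-en-2-yl)octahydro-1-benzofuran-6-yl]methyl acetate, via Mannich base 33 (not isolated)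
Conditions: CH2=NMe2+ I−, Et3N, CH2Cl2, rt
Reagents that add atoms: Eschenmoser's salt, C=[N+](C)C.[I-]
Why: Mannich α-methylenation of an aldehyde; the enol adds to the iminium salt and the Mannich base eliminates dimethylamine to the 2-substituted acrolein, the mild base leaving C5 and the lactone untouched.

**Compound list**
1 | tert-butyldimethyl(prop-2-yn-1-yloxy)silane | C#CCO[Si](C)(C)C(C)(C)C | starting material
2 | ethyl 2,2-diethoxyacetate | CCOC(OCC)C(=O)OCC | starting material
3 | lithium acetylide of 1 | [Li]C#CCO[Si](C)(C)C(C)(C)C | intermediate (not isolated)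
4 | 5-(TBS-oxy)-1,1-diethoxypent-3-yn-2-one | CCOC(OCC)C(=O)C#CCO[Si](C)(C)C(C)(C)C | intermediate
5 | (2R)-5-(TBS-oxy)-1,1-diethoxypent-3-yn-2-ol | CCOC(OCC)[C@H](O)C#CCO[Si](C)(C)C(C)(C)C | intermediate
6 | sodium cyclic alkenylaluminate (five-membered O–Al–C=C ring, two 2-methoxyethoxy groups on Al) | CCOC(OCC)[C@@H]1O[Al-](OCCOC)(OCCOC)C(CO[Si](C)(C)C(C)(C)C)=C1.[Na+] | intermediate (not isolated)
7 | (2R,3Z)-5-(TBS-oxy)-1,1-diethoxy-4-iodopent-3-en-2-ol | CCOC(OCC)[C@H](O)/C=C(I)/CO[Si](C)(C)C(C)(C)C | intermediate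
8 | tributyl(ethenyl)stannane | C=C[Sn](CCCC)(CCCC)CCCC | starting material
9 | (2R,3E)-4-[(TBS-oxy)methyl]-1,1-diethoxyhexa-3,5-dien-2-ol | CCOC(OCC)[C@H](O)/C=C(C=C)/CO[Si](C)(C)C(C)(C)C | intermediate
10 | N,N-dimethylacetamide dimethyl acetal | CC(OC)(OC)N(C)C | starting material
11 | ketene N,O-acetal of 9 | C=C(N(C)C)O[C@@H](C(OCC)OCC)/C=C(C=C)/CO[Si](C)(C)C(C)(C)C | intermediate (not isolated)
12 | (3R,4E)-3-[(TBS-oxy)methyl]-3-ethenyl-6,6-diethoxy-N,N-dimethylhex-4-enamide | CN(C)C(=O)C[C@](C=C)(CO[Si](C)(C)C(C)(C)C)/C=C/C(OCC)OCC | intermediate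
13 | (3R,4E)-3-[(TBS-oxy)methyl]-3-ethenyl-N,N-dimethyl-6-oxohex-4-enamide | CN(C)C(=O)C[C@](C=C)(CO[Si](C)(C)C(C)(C)C)/C=C/C=O | intermediate
14 | tert-butyl acetate | CC(=O)OC(C)(C)C | starting material
15 | lithium enolate of tert-butyl acetate | C=C(O[Li])OC(C)(C)C | intermediate (not isolated)
16 | cyclopentadienyl bis(diacetone-D-glucos-3-O-yl) titanium enolate of tert-butyl acetate | C=C(OC(C)(C)C)O[Ti](C1C=CC=C1)(O[C@H]1[C@H](O[C@@H]2OC(C)(C)O[C@H]12)[C@H]1COC(C)(C)O1)O[C@H]1[C@H](O[C@@H]2OC(C)(C)O[C@H]12)[C@H]1COC(C)(C)O1 | intermediate (not isolated)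
17 | tert-butyl (3R,4E,6R)-6-[(TBS-oxy)methyl]-6-[2-(dimethylamino)-2-oxoethyl]-3-hydroxyocta-4,7-dienoate | CC(C)(C)OC(=O)C[C@@H](O)/C=C/[C@@](C=C)(CO[Si](C)(C)C(C)(C)C)CC(=O)N(C)C | intermediate
18 | triethyl orthoacetate | CCOC(C)(OCC)OCC | starting material
19 | mixed ketene acetal of 17 | C=C(OCC)O[C@H](CC(=O)OC(C)(C)C)/C=C/[C@@](C=C)(CO[Si](C)(C)C(C)(C)C)CC(=O)N(C)C | intermediate (not isolated)
20 | 1-tert-butyl 7-ethyl (3E,5R)-5-[(2R)-1-(TBS-oxy)-2-[2-(dimethylamino)-2-oxoethyl]but-3-en-2-yl]hept-3-enedioate | CN(C)C(=O)C[C@](C=C)(CO[Si](C)(C)C(C)(C)C)[C@H](CC(=O)OCC)/C=C/CC(=O)OC(C)(C)C | intermediate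
21 | tert-butyl (3E,5R)-5-[(2R)-1-(TBS-oxy)-2-[2-(dimethylamino)-2-oxoethyl]but-3-en-2-yl]-7-hydroxyhept-3-enoate | CN(C)C(=O)C[C@](C=C)(CO[Si](C)(C)C(C)(C)C)[C@H](CCO)/C=C/CC(=O)OC(C)(C)C | intermediate
22 | tert-butyl (3E,5R)-5-[(2R)-1-(TBS-oxy)-2-[2-(dimethylamino)-2-oxoethyl]but-3-en-2-yl]-7-(TBDPS-oxy)hept-3-enoate | CN(C)C(=O)C[C@](C=C)(CO[Si](C)(C)C(C)(C)C)[C@H](CCO[Si](c1ccccc1)(c1ccccc1)C(C)(C)C)/C=C/CC(=O)OC(C)(C)C | intermediate
23 | tert-butyl (3E,5R,6R)-6-[(TBS-oxy)methyl]-5-[2-(TBDPS-oxy)ethyl]-6-ethenyl-8-oxooct-3-enoate | O=CC[C@](C=C)(CO[Si](C)(C)C(C)(C)C)[C@H](CCO[Si](c1ccccc1)(c1ccccc1)C(C)(C)C)/C=C/CC(=O)OC(C)(C)C | intermediate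
24 | O-tert-butyl lactonium ion with aluminate-bound C8 oxygen (zwitterion) | C=C[C@]1(CO[Si](C)(C)C(C)(C)C)C[C@H](O[Al-](C)(Cl)Cl)[C@H]2CC(OC(C)(C)C)=[O+][C@@H]2[C@H]1CCO[Si](c1ccccc1)(c1ccccc1)C(C)(C)C | intermediate (not isolated)
25 | (3aR,4S,6R,7S,7aR)-6-[(TBS-oxy)methyl]-7-[2-(TBDPS-oxy)ethyl]-6-ethenyl-4-hydroxyhexahydro-1-benzofuran-2(3H)-one (trans-fused lactone) | C=C[C@]1(CO[Si](C)(C)C(C)(C)C)C[C@H](O)[C@H]2CC(=O)O[C@@H]2[C@H]1CCO[Si](c1ccccc1)(c1ccccc1)C(C)(C)C | intermediate
26 | 3-[(dimethylamino)methyl] derivative of 25 (C3 epimers) | C=C[C@]1(CO[Si](C)(C)C(C)(C)C)C[C@H](O)[C@H]2C(CN(C)C)C(=O)O[C@@H]2[C@H]1CCO[Si](c1ccccc1)(c1ccccc1)C(C)(C)C | intermediate (not isolated)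
27 | trimethylammonium iodide of 26 | C=C[C@]1(CO[Si](C)(C)C(C)(C)C)C[C@H](O)[C@H]2C(C[N+](C)(C)C)C(=O)O[C@@H]2[C@H]1CCO[Si](c1ccccc1)(c1ccccc1)C(C)(C)C.[I-] | intermediate (not isolated)
28 | (3aR,4S,6R,7S,7aR)-6-[(TBS-oxy)methyl]-7-[2-(TBDPS-oxy)ethyl]-6-ethenyl-4-hydroxy-3-methylidenehexahydro-1-benzofuran-2(3H)-one | C=C[C@]1(CO[Si](C)(C)C(C)(C)C)C[C@H](O)[C@H]2C(=C)C(=O)O[C@@H]2[C@H]1CCO[Si](c1ccccc1)(c1ccccc1)C(C)(C)C | intermediate
29 | (3aR,4S,6R,7S,7aR)-7-[2-(TBDPS-oxy)ethyl]-6-ethenyl-4-hydroxy-6-(hydroxymethyl)-3-methylidenehexahydro-1-benzofuran-2(3H)-one | C=C[C@]1(CO)C[C@H](O)[C@H]2C(=C)C(=O)O[C@@H]2[C@H]1CCO[Si](c1ccccc1)(c1ccccc1)C(C)(C)C | intermediate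
30 | [(3aR,4S,6R,7S,7aR)-4-acetoxy-7-[2-(TBDPS-oxy)ethyl]-6-ethenyl-3-methylidene-2-oxooctahydro-1-benzofuran-6-yl]methyl acetate | C=C[C@]1(COC(C)=O)C[C@H](OC(C)=O)[C@H]2C(=C)C(=O)O[C@@H]2[C@H]1CCO[Si](c1ccccc1)(c1ccccc1)C(C)(C)C | intermediate
31 | [(3aR,4S,6R,7S,7aR)-4-acetoxy-6-ethenyl-7-(2-hydroxyethyl)-3-methylidene-2-oxooctahydro-1-benzofuran-6-yl]methyl acetate | C=C[C@]1(COC(C)=O)C[C@H](OC(C)=O)[C@H]2C(=C)C(=O)O[C@@H]2[C@H]1CCO | intermediate
32 | [(3aR,4S,6R,7S,7aR)-4-acetoxy-6-ethenyl-3-methylidene-2-oxo-7-(2-oxoethyl)octahydro-1-benzofuran-6-yl]methyl acetate | C=C[C@]1(COC(C)=O)C[C@H](OC(C)=O)[C@H]2C(=C)C(=O)O[C@@H]2[C@H]1CC=O | intermediate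
33 | α-[(dimethylamino)methyl] aldehyde from 32 (epimers at the new center) | C=C[C@]1(COC(C)=O)C[C@H](OC(C)=O)[C@H]2C(=C)C(=O)O[C@@H]2[C@H]1C(CN(C)C)C=O | intermediate (not isolated)
34 | [(3aR,4S,6R,7R,7aR)-4-acetoxy-6-ethenyl-3-methylidene-2-oxo-7-(3-oxoprop-1-en-2-yl)octahydro-1-benzofuran-6-yl]methyl acetate (CNP0200597.1) | C=C[C@]1(COC(C)=O)C[C@H](OC(C)=O)[C@H]2C(=C)C(=O)O[C@@H]2[C@H]1C(=C)C=O | target

**Step count and risks**
Total step count: 18. Longest linear sequence: 18 steps (from 1 to 34).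

Steps most likely to fail:

1. Step 12 (key step). The unactivated 1,2-disubstituted alkene may add too slowly to the aldehyde complex, so that chloride transfer to the C6 cation, proton loss or attack through C6 takes over before the ester closes the lactone. The fallback sets out from aldehyde 23 and returns at hydroxy lactone 25. The aldehyde is converted into its 1,3-dioxane acetal, tert-butyl (3E,5R,6R)-6-[(TBS-oxy)methyl]-5-[2-(TBDPS-oxy)ethyl]-7-(1,3-dioxan-2-yl)-6-ethenylhept-3-enoate F1 (1,3-bis(trimethylsilyloxy)propane, TMSOTf cat., CH2Cl2, −78 °C). Ionization with TiCl4 (CH2Cl2, −78 °C) starts a Johnson-type acetal-initiated cation–olefin cyclization: the cyclic oxocarbenium ion is a stronger electrophile than the aldehyde complex, and the ester again closes the lactone, giving the 4-(3-hydroxypropoxy) lactone F2. Dess–Martin oxidation to the 4-(3-oxopropoxy) lactone F3, then β-elimination with DBU, removes the tether and should give 25.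

2. Step 8. Acid-promoted dehydration of the β-hydroxy ester to a dienoate may compete with a slow [3,3] shift at the terminus next to the quaternary carbon. The fallback sets out from alcohol 17 and returns at alcohol 21. Transvinylation (Hg(OAc)2 cat., ethyl vinyl ether, reflux) gives the allyl vinyl ether, tert-butyl (3R,4E,6R)-6-[(TBS-oxy)methyl]-6-[2-(dimethylamino)-2-oxoethyl]-3-(ethenyloxy)octa-4,7-dienoate F4. Its acid-free thermal Claisen rearrangement (toluene, 110 °C) should give the aldehyde, tert-butyl (3E,5R)-5-[(2R)-1-(TBS-oxy)-2-[2-(dimethylamino)-2-oxoethyl]but-3-en-2-yl]-7-oxohept-3-enoate F5, with the same chirality transfer. NaBH4 (MeOH, 0 °C) then gives 21, which also makes the ester differentiation of step 9 unnecessary.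

3. Step 5. Chirality transfer may erode through a boat transition state at the fully substituted terminus, and the diene may react thermally at 110 °C. The fallback sets out from dienol 9 and returns at amide 12. Acetylation (Ac2O, pyridine) gives (2R,3E)-4-[(TBS-oxy)methyl]-1,1-diethoxyhexa-3,5-dien-2-yl acetate F6. Ireland–Claisen rearrangement of its silyl ketene acetal (LiN(iPr)2, TMSCl, THF, −78 °C → rt) should give (3R,4E)-3-[(TBS-oxy)methyl]-3-ethenyl-6,6-diethoxyhex-4-enoic acid F7 at a much lower temperature. Amide coupling (Me2NH·HCl, EDC, HOBt, i-Pr2NEt) then gives 12.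

**Further compounds**
F1 | step 12 | tert-butyl (3E,5R,6R)-6-[(TBS-oxy)methyl]-5-[2-(TBDPS-oxy)ethyl]-7-(1,3-dioxan-2-yl)-6-ethenylhept-3-enoate | C1(C[C@](C=C)(CO[Si](C)(C)C(C)(C)C)[C@H](CCO[Si](c2ccccc2)(c2ccccc2)C(C)(C)C)/C=C/CC(=O)OC(C)(C)C)OCCCO1
F2 | step 12 | (3aR,4S,6R,7S,7aR)-6-[(TBS-oxy)methyl]-7-[2-(TBDPS-oxy)ethyl]-6-ethenyl-4-(3-hydroxypropoxy)hexahydro-1-benzofuran-2(3H)-one | C=C[C@]1(CO[Si](C)(C)C(C)(C)C)C[C@H](OCCCO)[C@H]2CC(=O)O[C@@H]2[C@H]1CCO[Si](c1ccccc1)(c1ccccc1)C(C)(C)C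
F3 | step 12 | (3aR,4S,6R,7S,7aR)-6-[(TBS-oxy)methyl]-7-[2-(TBDPS-oxy)ethyl]-6-ethenyl-4-(3-oxopropoxy)hexahydro-1-benzofuran-2(3H)-one | C=C[C@]1(CO[Si](C)(C)C(C)(C)C)C[C@H](OCCC=O)[C@H]2CC(=O)O[C@@H]2[C@H]1CCO[Si](c1ccccc1)(c1ccccc1)C(C)(C)C
F4 | step 8 | tert-butyl (3R,4E,6R)-6-[(TBS-oxy)methyl]-6-[2-(dimethylamino)-2-oxoethyl]-3-(ethenyloxy)octa-4,7-dienoate | C=CO[C@H](CC(=O)OC(C)(C)C)/C=C/[C@@](C=C)(CO[Si](C)(C)C(C)(C)C)CC(=O)N(C)C
F5 | step 8 | tert-butyl (3E,5R)-5-[(2R)-1-(TBS-oxy)-2-[2-(dimethylamino)-2-oxoethyl]but-3-en-2-yl]-7-oxohept-3-enoate | CN(C)C(=O)C[C@](C=C)(CO[Si](C)(C)C(C)(C)C)[C@H](CC=O)/C=C/CC(=O)OC(C)(C)C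
F6 | step 5 | (2R,3E)-4-[(TBS-oxy)methyl]-1,1-diethoxyhexa-3,5-dien-2-yl acetate | CCOC(OCC)[C@H](OC(C)=O)/C=C(C=C)/CO[Si](C)(C)C(C)(C)C
F7 | step 5 | (3R,4E)-3-[(TBS-oxy)methyl]-3-ethenyl-6,6-diethoxyhex-4-enoic acid | OC(=O)C[C@](C=C)(CO[Si](C)(C)C(C)(C)C)/C=C/C(OCC)OCC
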